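**Retrosynthetic overview**
- The target is the (3R)-isoflavanone 24. The two MOM ethers come off last; before that, C3–H is set by enantioselective palladium-catalysed decarboxylative protonation of the racemic allyl 4-oxochromane-3-carboxylate 22.
- Ring C of 22 is made in one operation from benzyne precursor 9 and hydroxymethyl malonate 20, forming O1–C8a and C4–C4a.
- The strategy rests on this feature: ring C hangs O1 and the C4 carbonyl on the adjacent ring A carbons C8a and C4a, and the C5 oxygen next to C4a polarises a 4a,8a-aryne so that oxygen adds at C8a and the carbanion sits at C4a.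
- 20 comes from 2,4-dihydroxybenzaldehyde: chromene formation, O-methylation, one-carbon homologation to the allyl arylacetate, C-carboxylation and hydroxymethylation. 9 comes from phloroglucinol by carbamate-directed ortho-silylation.
- Ring order: rings A and B are bought, the dimethylpyran ring of the chromene is closed first (step 5), ring C last (step 12).

Key step: step 12

The enantiomer of t-BuPHOX, 4-tert-butyl-2-[2-(diphenylphosphino)phenyl]-4,5-dihydrooxazole, is chosen to deliver the 3R ketone in step 13.

**Step 1**
Reactants: 1 phloroglucinol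
Product: 2 3,5-bis(methoxymethoxy)phenol
Conditions: MOMCl (2.0 equiv), i-Pr2NEt, DMF, 0 °C to rt; chromatography
Reagents that add atoms: chloromethyl methyl ether, COCCl
Why: O-alkylation of the phenoxide with an α-chloro ether under stoichiometric control should give the bis-ether as the main component of a statistical mixture, separable from mono- and tris-ether, with the mono-ether recyclable.

**Step 2**
Reactants: 2 3,5-bis(methoxymethoxy)phenol
Product: 3 3,5-bis(methoxymethoxy)phenyl N-isopropylcarbamate
Conditions: i-PrNCO, Et3N (cat.), CH2Cl2, rt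
Reagents that add atoms: isopropyl isocyanate, CC(C)N=C=O
Why: Amine-catalysed addition of a phenol to an isocyanate (carbamoylation) installs the strongest ortho-directing group on the ring in a form that is later removed by base alone.

**Step 3**
Reactants: 3 3,5-bis(methoxymethoxy)phenyl N-isopropylcarbamate
Product: 7 3,5-bis(methoxymethoxy)-2-(trimethylsilyl)phenyl N-isopropylcarbamate, via N-silyl carbamate 4 (not isolated), via aryllithium 5 (not isolated), via N-silyl C-silyl carbamate 6 (not isolated)
Conditions: TMSOTf (1.05 equiv), TMEDA, Et2O, 0 °C; n-BuLi, TMEDA, −78 °C; TMSCl, −78 °C to rt; MeOH, aq. NH4Cl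
Reagents that add atoms: chlorotrimethylsilane, C[Si](C)(C)Cl (the C-silyl group); trimethylsilyl triflate, C[Si](C)(C)OS(=O)(=O)C(F)(F)F (only the transient N-silyl group of 4 to 6, lost on work-up)
Why: Directed ortho-metalation with in situ N-silyl protection of the secondary carbamate should lithiate one of the two equivalent positions flanked by the carbamate and a MOM ether (carbamate outranks MOM as director), and TMSCl then silylates that carbon.

**Step 4**
Reactants: 7 3,5-bis(methoxymethoxy)-2-(trimethylsilyl)phenyl N-isopropylcarbamate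
Product: 9 3,5-bis(methoxymethoxy)-2-(trimethylsilyl)phenyl trifluoromethanesulfonate, via silylphenol 8 (not isolated)
Conditions: Et2NH, DBU, MeCN, 40 °C; then PhNTf2, rt
Reagents that add atoms: N-phenylbis(trifluoromethanesulfonimide), O=S(=O)(N(c1ccccc1)S(=O)(=O)C(F)(F)F)C(F)(F)F
Why: E1cB cleavage of the N-monoalkyl carbamate (isocyanate trapped by Et2NH as a urea) frees the ortho-silyl phenoxide, which is triflated in the same pot, the standard one-pot access to ortho-silylaryl triflates.

**Step 5**
Reactants: 10 2,4-dihydroxybenzaldehyde; 11 3-methylbut-2-enal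
Product: 12 5-hydroxy-2,2-dimethyl-2H-chromene-6-carbaldehyde
Conditions: pyridine, 120 °C (sealed tube)
Reagents that add atoms: none
Why: Base-mediated condensation of the enal at C3 followed by oxa-6π electrocyclisation (chromenylation) should engage the 4-OH and C3, because the 2-OH is tied up in a hydrogen bond to the aldehyde, giving the angular chromene.

**Step 6**
Reactants: 12 5-hydroxy-2,2-dimethyl-2H-chromene-6-carbaldehyde
Product: 13 5-methoxy-2,2-dimethyl-2H-chromene-6-carbaldehyde
Conditions: MeI, K2CO3, DMF, 40 °C
Reagents that add atoms: iodomethane, CI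
Why: Williamson methylation in a dipolar aprotic solvent overcomes the chelation of the phenol to the aldehyde.

**Step 7**
Reactants: 13 5-methoxy-2,2-dimethyl-2H-chromene-6-carbaldehyde
Product: 15 2-(5-methoxy-2,2-dimethyl-2H-chromen-6-yl)acetonitrile, via tosyloxazoline 14 (not isolated)
Conditions: TosMIC, t-BuOK, DME, −40 °C; then MeOH, reflux
Reagents that add atoms: p-toluenesulfonylmethyl isocyanide (TosMIC), Cc1ccc(cc1)S(=O)(=O)C[N+]#[C-]
Why: Van Leusen reductive cyanation: the TosMIC anion adds to the aldehyde and closes to the 4-tosyl-2-oxazoline, which on methanolysis loses the formyl carbon as methyl formate and then sulfinate, giving the one-carbon homologated nitrile under basic conditions that spare the chromene.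

**Step 8**
Reactants: 15 2-(5-methoxy-2,2-dimethyl-2H-chromen-6-yl)acetonitrile
Product: 16 2-(5-methoxy-2,2-dimethyl-2H-chromen-6-yl)acetic acid
Conditions: KOH, EtOH–H2O, reflux; then 1 M HCl to pH 3, 0 °C
Reagents that add atoms: water (delivered as hydroxide), O
Why: Alkaline nitrile hydrolysis, to which the chromene and the aryl methyl ether are inert, followed by cold acidification to the free acid.

**Step 9**
Reactants: 16 2-(5-methoxy-2,2-dimethyl-2H-chromen-6-yl)acetic acid
Product: 17 allyl 2-(5-methoxy-2,2-dimethyl-2H-chromen-6-yl)acetate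
Conditions: allyl bromide, K2CO3, DMF, rt
Reagents that add atoms: allyl bromide, C=CCBr
Why: SN2 O-alkylation of the carboxylate gives the allyl ester without acid.

**Step 10**
Reactants: 17 allyl 2-(5-methoxy-2,2-dimethyl-2H-chromen-6-yl)acetate; 18 diallyl carbonate
Product: 19 diallyl 2-(5-methoxy-2,2-dimethyl-2H-chromen-6-yl)malonate
Conditions: NaH (2.2 equiv), 18 (3 equiv), THF, 60 °C; AcOH quench
Reagents that add atoms: none
Why: Claisen-type C-alkoxycarbonylation of the arylacetate enolate with a dialkyl carbonate is driven by deprotonation of the arylmalonate formed, and matching allyl groups make any transesterification degenerate.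

**Step 11**
Reactants: 19 diallyl 2-(5-methoxy-2,2-dimethyl-2H-chromen-6-yl)malonate
Product: 20 diallyl 2-(hydroxymethyl)-2-(5-methoxy-2,2-dimethyl-2H-chromen-6-yl)malonate
Conditions: 37% aq. CH2O (excess), KHCO3 (cat.), THF, rt; aq. NH4Cl before concentration
Reagents that add atoms: formaldehyde, C=O
Why: Base-catalysed aldol addition (hydroxymethylation) of the acidic malonate C–H to formaldehyde, held on the adduct side by excess formaldehyde and by neutralising before concentration so that retro-aldol cannot set in.

**Step 12**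
Reactants: 9 3,5-bis(methoxymethoxy)-2-(trimethylsilyl)phenyl trifluoromethanesulfonate; 20 diallyl 2-(hydroxymethyl)-2-(5-methoxy-2,2-dimethyl-2H-chromen-6-yl)malonate
Product: 22 allyl 5,7-bis(methoxymethoxy)-3-(5-methoxy-2,2-dimethyl-2H-chromen-6-yl)-4-oxochromane-3-carboxylate (racemic), via benzyne 21 (not isolated)
Conditions: 9 (2 equiv, in portions), CsF (4 equiv), 18-crown-6 (0.5 equiv), 4 Å MS, THF, 0 °C to rt
Reagents that add atoms: none
Why: Proposed new method: fluoride-induced 1,2-elimination of 9 gives benzyne 21, the fluoride-activated primary hydroxyl of 20 adds at C8a, the aryne carbon remote from the C5 OMOM group, and the C4a aryl anion left next to that group attacks one of the two allyl esters and expels allyloxide, which carries the hydroxyl proton away as allyl alcohol. The closest known reaction type is the CsF-mediated annulation of arynes with salicylate esters to xanthones (O-arylation, then intramolecular acyl substitution), and O-arylation of aliphatic alcohols by silylaryl triflate-derived arynes is also known; new here is an aliphatic β-hydroxy ester as the partner. Ring C closes by 6-exo-trig acyl substitution, helped by the fully substituted C3 (Thorpe–Ingold effect) and by two equivalent ester acceptors. C3 becomes a stereocentre, but the two esters are enantiotopic and no control is exerted or needed, because 22 is carried on as the racemate and C3 is flattened to the palladium enolate in step 13. The step needs O-attack at C8a, which the inductive effect of the flanking C5 oxygen and the resulting aryne distortion secure. It also needs ring closure to outrun protonation of the aryl anion and retro-aldol loss of formaldehyde from the alkoxide, for which the aprotic medium, fluoride as the only base, the low temperature and the excess of 9 (which also scavenges allyloxide) are chosen.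

**Step 13**
Reactants: 22 allyl 5,7-bis(methoxymethoxy)-3-(5-methoxy-2,2-dimethyl-2H-chromen-6-yl)-4-oxochromane-3-carboxylate (racemic)
Product: 23 (3R)-5,7-bis(methoxymethoxy)-3-(5-methoxy-2,2-dimethyl-2H-chromen-6-yl)chroman-4-one
Conditions: Pd2(dba)3 (5 mol %), t-BuPHOX (12.5 mol %, enantiomer giving the 3R ketone), HCO2H (6 equiv), 4 Å MS, 1,4-dioxane, 40 °C
Reagents that add atoms: none
Why: Palladium-catalysed enantioselective decarboxylative protonation: zerovalent palladium ionises the allyl ester, CO2 is lost, and the chiral phosphinooxazoline-bound palladium enolate is protonated by formic acid on one face (the ortho-methoxy group of ring B sharpens the facial bias) while formate reduces the allyl ligand to propene, a reaction type known for α-aryl β-keto allyl esters of chromanones.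

**Step 14**
Reactants: 23 (3R)-5,7-bis(methoxymethoxy)-3-(5-methoxy-2,2-dimethyl-2H-chromen-6-yl)chroman-4-one
Product: 24 (3R)-5,7-dihydroxy-3-(5-methoxy-2,2-dimethyl-2H-chromen-6-yl)chroman-4-one
Conditions: HCl (1.25 M in MeOH), THF, 30 °C, monitored; pH 7 phosphate buffer quench
Reagents that add atoms: none
Why: Acid-catalysed transacetalisation of the two aryl MOM ethers to dimethoxymethane under mild, base-free conditions should leave the C3–H stereocentre and the chromene double bond untouched, the peri C5 acetal going first and the C7 acetal second.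

**Compound list**
1 | phloroglucinol | Oc1cc(O)cc(O)c1 | starting material
2 | 3,5-bis(methoxymethoxy)phenol | COCOc1cc(O)cc(OCOC)c1 | intermediate
3 | 3,5-bis(methoxymethoxy)phenyl N-isopropylcarbamate | CC(C)NC(=O)Oc1cc(OCOC)cc(OCOC)c1 | intermediate
4 | 3,5-bis(methoxymethoxy)phenyl N-isopropyl-N-(trimethylsilyl)carbamate (not isolated) | CC(C)N([Si](C)(C)C)C(=O)Oc1cc(OCOC)cc(OCOC)c1 | intermediate
5 | 2-lithio derivative of 4 (not isolated) | CC(C)N([Si](C)(C)C)C(=O)Oc1cc(OCOC)cc(OCOC)c1[Li] | intermediate
6 | 3,5-bis(methoxymethoxy)-2-(trimethylsilyl)phenyl N-isopropyl-N-(trimethylsilyl)carbamate (not isolated) | CC(C)N([Si](C)(C)C)C(=O)Oc1cc(OCOC)cc(OCOC)c1[Si](C)(C)C | intermediate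
7 | 3,5-bis(methoxymethoxy)-2-(trimethylsilyl)phenyl N-isopropylcarbamate | CC(C)NC(=O)Oc1cc(OCOC)cc(OCOC)c1[Si](C)(C)C | intermediate
8 | 3,5-bis(methoxymethoxy)-2-(trimethylsilyl)phenol (not isolated) | COCOc1cc(O)c([Si](C)(C)C)c(OCOC)c1 | intermediate
9 | 3,5-bis(methoxymethoxy)-2-(trimethylsilyl)phenyl trifluoromethanesulfonate | COCOc1cc(OCOC)c([Si](C)(C)C)c(OS(=O)(=O)C(F)(F)F)c1 | intermediate
10 | 2,4-dihydroxybenzaldehyde | O=Cc1ccc(O)cc1O | starting material
11 | 3-methylbut-2-enal | CC(C)=CC=O | starting material
12 | 5-hydroxy-2,2-dimethyl-2H-chromene-6-carbaldehyde | CC1(C)C=Cc2c(O)c(C=O)ccc2O1 | intermediate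
13 | 5-methoxy-2,2-dimethyl-2H-chromene-6-carbaldehyde | COc1c(C=O)ccc2OC(C)(C)C=Cc12 | intermediate
14 | 5-(5-methoxy-2,2-dimethyl-2H-chromen-6-yl)-4-tosyl-4,5-dihydro-1,3-oxazole (racemic, relative configuration not defined, not isolated) | COc1c(C2OC=NC2S(=O)(=O)c2ccc(C)cc2)ccc2OC(C)(C)C=Cc12 | intermediate
15 | 2-(5-methoxy-2,2-dimethyl-2H-chromen-6-yl)acetonitrile | COc1c(CC#N)ccc2OC(C)(C)C=Cc12 | intermediate
16 | 2-(5-methoxy-2,2-dimethyl-2H-chromen-6-yl)acetic acid | COc1c(CC(=O)O)ccc2OC(C)(C)C=Cc12 | intermediate
17 | allyl 2-(5-methoxy-2,2-dimethyl-2H-chromen-6-yl)acetate | COc1c(CC(=O)OCC=C)ccc2OC(C)(C)C=Cc12 | intermediate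
18 | diallyl carbonate | C=CCOC(=O)OCC=C | starting material
19 | diallyl 2-(5-methoxy-2,2-dimethyl-2H-chromen-6-yl)malonate | C=CCOC(=O)C(C(=O)OCC=C)c1ccc2OC(C)(C)C=Cc2c1OC | intermediate
20 | diallyl 2-(hydroxymethyl)-2-(5-methoxy-2,2-dimethyl-2H-chromen-6-yl)malonate | C=CCOC(=O)C(CO)(C(=O)OCC=C)c1ccc2OC(C)(C)C=Cc2c1OC | intermediate
21 | 3,5-bis(methoxymethoxy)benzyne (not isolated) | COCOC1=CC#CC(OCOC)=C1 | intermediate
22 | allyl 5,7-bis(methoxymethoxy)-3-(5-methoxy-2,2-dimethyl-2H-chromen-6-yl)-4-oxochromane-3-carboxylate (racemic) | C=CCOC(=O)C1(c2ccc3OC(C)(C)C=Cc3c2OC)COc2cc(OCOC)cc(OCOC)c2C1=O | intermediate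
23 | (3R)-5,7-bis(methoxymethoxy)-3-(5-methoxy-2,2-dimethyl-2H-chromen-6-yl)chroman-4-one | COc1c([C@@H]2COc3cc(OCOC)cc(OCOC)c3C2=O)ccc2c1C=CC(C)(C)O2 | intermediate
24 | (3R)-5,7-dihydroxy-3-(5-methoxy-2,2-dimethyl-2H-chromen-6-yl)chroman-4-one | COc1c([C@@H]2COc3cc(O)cc(O)c3C2=O)ccc2c1C=CC(C)(C)O2 | target

Total step count: 14.
Longest linear sequence: 10 steps (steps 5 to 14); the ring A branch (steps 1 to 4) joins at step 12.

**Steps most likely to fail**

1. Step 12 (proposed new method). Three processes may divert it:
   - retro-aldol loss of formaldehyde from the alkoxide, with the freed malonate anion then consumed by the aryne;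
   - protonation of the aryl anion before it reaches an ester, which stops at the open aryl ether;
   - capture of the aryne by the styrene-like chromene double bond.

   The fallback uses known chemistry, sets out from 3 and 20 and returns at 22. Aryllithium 5, generated from 3 as in step 3, is quenched with iodine in place of TMSCl to give 2-iodo-3,5-bis(methoxymethoxy)phenyl N-isopropyl-N-(trimethylsilyl)carbamate F1, which loses its N-silyl group on aqueous work-up to give 2-iodo-3,5-bis(methoxymethoxy)phenyl N-isopropylcarbamate F2. Et2NH and DBU in MeCN then free 2-iodo-3,5-bis(methoxymethoxy)phenol F3. Mitsunobu etherification of F3 with 20 (PPh3, DIAD, toluene, 60 °C), which never passes through a free alkoxide, should give diallyl 2-{[2-iodo-3,5-bis(methoxymethoxy)phenoxy]methyl}-2-(5-methoxy-2,2-dimethyl-2H-chromen-6-yl)malonate F4. Iodine–magnesium exchange with i-PrMgCl·LiCl (THF, −40 °C to 0 °C) then places the metal on C4a, and Parham-type intramolecular acylation onto one allyl ester closes ring C to 22.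

2. Step 13. Poor facial selectivity in the protonation of the palladium enolate, or protonation by adventitious acid away from the metal, would give 23 in low enantiomeric purity. The fallback sets out from 22 and returns at 23. Achiral deallylative decarboxylation (Pd(OAc)2, PPh3, HCO2H–Et3N, THF) gives racemic 5,7-bis(methoxymethoxy)-3-(5-methoxy-2,2-dimethyl-2H-chromen-6-yl)chroman-4-one F5. Asymmetric transfer hydrogenation with dynamic kinetic resolution (RuCl[(R,R)-TsDPEN](p-cymene), HCO2H–Et3N, EtOAc, 40 °C) racemises C3 through the enol while reducing one enantiomer, a known process for isoflavanones. On the usual model for aryl ketones it should give (3R,4R)-cis-5,7-bis(methoxymethoxy)-3-(5-methoxy-2,2-dimethyl-2H-chromen-6-yl)chroman-4-ol F6, and the antipodal catalyst is taken if the sense proves opposite. Dess–Martin periodinane (CH2Cl2, 0 °C) then re-oxidises C4 without touching C3 and returns 23.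

3. Step 14. Acid-catalysed enolisation at C3 while the slower C7 acetal is being cleaved would erode the enantiomeric purity. The fallback sets out from 22 and returns at 24, and moves the acid step to before the stereocentre exists. Aqueous HCl in THF at 40 °C cleaves both acetals of racemic 22 to allyl 5,7-dihydroxy-3-(5-methoxy-2,2-dimethyl-2H-chromen-6-yl)-4-oxochromane-3-carboxylate F7. TBSOTf and 2,6-lutidine in CH2Cl2 give allyl 5,7-bis(tert-butyldimethylsilyloxy)-3-(5-methoxy-2,2-dimethyl-2H-chromen-6-yl)-4-oxochromane-3-carboxylate F8. The decarboxylative protonation of step 13 is run on F8 to give (3R)-5,7-bis(tert-butyldimethylsilyloxy)-3-(5-methoxy-2,2-dimethyl-2H-chromen-6-yl)chroman-4-one F9. HF·pyridine buffered with pyridine in THF at 0 °C then removes both silyl groups under near-neutral conditions to give 24.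

**Further compounds**
F1 | step 12 | 2-iodo-3,5-bis(methoxymethoxy)phenyl N-isopropyl-N-(trimethylsilyl)carbamate | CC(C)N([Si](C)(C)C)C(=O)Oc1cc(OCOC)cc(OCOC)c1I
F2 | step 12 | 2-iodo-3,5-bis(methoxymethoxy)phenyl N-isopropylcarbamate | CC(C)NC(=O)Oc1cc(OCOC)cc(OCOC)c1I
F3 | step 12 | 2-iodo-3,5-bis(methoxymethoxy)phenol | COCOc1cc(O)c(I)c(OCOC)c1
F4 | step 12 | diallyl 2-{[2-iodo-3,5-bis(methoxymethoxy)phenoxy]methyl}-2-(5-methoxy-2,2-dimethyl-2H-chromen-6-yl)malonate | C=CCOC(=O)C(COc1cc(OCOC)cc(OCOC)c1I)(C(=O)OCC=C)c1ccc2OC(C)(C)C=Cc2c1OC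
F5 | step 13 | 5,7-bis(methoxymethoxy)-3-(5-methoxy-2,2-dimethyl-2H-chromen-6-yl)chroman-4-one (racemic) | COc1c(C2COc3cc(OCOC)cc(OCOC)c3C2=O)ccc2c1C=CC(C)(C)O2
F6 | step 13 | (3R,4R)-5,7-bis(methoxymethoxy)-3-(5-methoxy-2,2-dimethyl-2H-chromen-6-yl)chroman-4-ol (cis) | COc1c([C@@H]2COc3cc(OCOC)cc(OCOC)c3[C@@H]2O)ccc2c1C=CC(C)(C)O2
F7 | step 14 | allyl 5,7-dihydroxy-3-(5-methoxy-2,2-dimethyl-2H-chromen-6-yl)-4-oxochromane-3-carboxylate (racemic) | C=CCOC(=O)C1(c2ccc3OC(C)(C)C=Cc3c2OC)COc2cc(O)cc(O)c2C1=O
F8 | step 14 | allyl 5,7-bis(tert-butyldimethylsilyloxy)-3-(5-methoxy-2,2-dimethyl-2H-chromen-6-yl)-4-oxochromane-3-carboxylate (racemic) | C=CCOC(=O)C1(c2ccc3OC(C)(C)C=Cc3c2OC)COc2cc(O[Si](C)(C)C(C)(C)C)cc(O[Si](C)(C)C(C)(C)C)c2C1=O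
F9 | step 14 | (3R)-5,7-bis(tert-butyldimethylsilyloxy)-3-(5-methoxy-2,2-dimethyl-2H-chromen-6-yl)chroman-4-one | COc1c([C@@H]2COc3cc(O[Si](C)(C)C(C)(C)C)cc(O[Si](C)(C)C(C)(C)C)c3C2=O)ccc2c1C=CC(C)(C)O2
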